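**Retrosynthetic overview**

1. Feature (lignan locants: guaiacyl half C7–C9, benzofuran half C1'–C9' with benzene ring B, dihydrofuran side chain C7''–C9''): in the dihydrofuran ring O4'–C7''–C8''–C5'–C4' the aryl ether bond O4'–C4' is the only bond to be made that touches neither stereocentre (C7'', C8''). C4' is para to C1', whose substituent C7' can be a formyl group that activates a C4' fluoride and later becomes a furofuran carbon.
2. Key disconnection: O4'–C4', by intramolecular SNAr of the C7'' alkoxide of an open-chain anti-1,2-diarylpropane-1,3-diol 9''-O-TIPS ether onto a 4-fluoro-3-methoxybenzaldehyde ring (15 → 17). The dihydrofuran ring is formed first.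
3. Precursor: C7''–C8'' by an auxiliary-controlled MgCl2-catalysed anti-aldol of a ring-B arylacetyl oxazolidinone (aryl from lithiation of the fluorobenzaldehyde acetal next to fluorine) with O-TIPS vanillin, then reduction, primary silylation and deacetalisation.
4. Furofuran: C7–C8 and C7'–C8' by two ligand-controlled alkynylations (1,4-diarylbutynediol); C8–C9 and C8'–C9' by anti-diiodination and double Pd cyclocarbonylation (both lactone rings); C8/C8' by hydrogenation anti to both aryl groups; LiAlH4, then the two tetrahydrofuran rings through primary tosylates (formed last).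
5. Global desilylation gives the target.

Key step: step 10

Assumption: the target is taken exactly as written, i.e. both aryl groups endo (concave face) on the 3,7-dioxabicyclo[3.3.0]octane, (1S,2S,5S,6S), and a cis-(2S,3S)-2,3-dihydrobenzofuran.

Abbreviations: TIPS = triisopropylsilyl; TMS = trimethylsilyl; ArG = 3-methoxy-4-(triisopropylsilyloxy)phenyl; Bf = (2S,3S)-7-methoxy-2-ArG-3-[(triisopropylsilyloxy)methyl]-2,3-dihydro-1-benzofuran-5-yl.

**Route**

Step 1
Reactants: 1 4-fluoro-3-methoxybenzaldehyde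
Product: 2 2-(4-fluoro-3-methoxyphenyl)-1,3-dioxolane
Conditions: ethylene glycol, TsOH·H2O (cat.), toluene, reflux, Dean–Stark trap
Reagents that add atoms: ethylene glycol, OCCO
Why: Acid-catalysed acetalisation with azeotropic removal of water masks the formyl group as a dioxolane that tolerates the lithium amide, the enolate chemistry and the hydride reduction that follow.

Step 2
Reactants: 2 2-(4-fluoro-3-methoxyphenyl)-1,3-dioxolane
Product: 4 2-[5-(1,3-dioxolan-2-yl)-2-fluoro-3-methoxyphenyl]ethanol, via aryllithium 3 (not isolated)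
Conditions: lithium 2,2,6,6-tetramethylpiperidide (from the amine and n-BuLi), THF, −78 °C; ethylene oxide, BF3·OEt2, −78 °C; aq NH4Cl
Reagents that add atoms: ethylene oxide, C1CO1; lithium 2,2,6,6-tetramethylpiperidide, [Li]N1C(C)(C)CCCC1(C)C (lithium in 3 only)
Why: Directed ortho-metalation, in which the hindered amide removes the most acidic and least crowded ring proton (next to fluorine, the future C5'), and the aryllithium, kept at −78 °C to prevent loss of LiF, opens BF3-activated ethylene oxide by SN2 attack.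

Step 3
Reactants: 4 2-[5-(1,3-dioxolan-2-yl)-2-fluoro-3-methoxyphenyl]ethanol
Product: 5 [5-(1,3-dioxolan-2-yl)-2-fluoro-3-methoxyphenyl]acetic acid
Conditions: TEMPO (cat.), NaOCl (cat.), NaClO2, MeCN/phosphate buffer (pH 6.7), 35 °C
Reagents that add atoms: sodium chlorite, [Na+].[O-]Cl=O
Why: TEMPO/hypochlorite-catalysed oxidation to the aldehyde (Anelli oxidation) followed in the same pot by chlorite oxidation to the acid (Pinnick-type) proceeds near neutral pH, where the dioxolane is stable.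

Step 4
Reactants: 5 [5-(1,3-dioxolan-2-yl)-2-fluoro-3-methoxyphenyl]acetic acid; 6 (S)-4-benzyl-1,3-oxazolidin-2-one
Product: 8 (4S)-4-benzyl-3-{[5-(1,3-dioxolan-2-yl)-2-fluoro-3-methoxyphenyl]acetyl}-1,3-oxazolidin-2-one, via mixed pivalic anhydride 7 (not isolated)
Conditions: pivaloyl chloride, Et3N, THF, −20 °C; then 6, LiCl, −20 °C → rt
Reagents that add atoms: pivaloyl chloride, CC(C)(C)C(=O)Cl (atoms in 7 only)
Why: N-acylation of the Evans auxiliary through the mixed anhydride, in which the oxazolidinone attacks the less hindered arylacetyl carbonyl and pivalate leaves.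

Step 5
Reactants: 9 vanillin (4-hydroxy-3-methoxybenzaldehyde)
Product: 10 3-methoxy-4-(triisopropylsilyloxy)benzaldehyde
Conditions: TIPSCl, imidazole, DMF, rt
Reagents that add atoms: chlorotriisopropylsilane, CC(C)[Si](Cl)(C(C)C)C(C)C
Why: Imidazole-promoted silyl ether formation gives an aryl TIPS ether that survives base, hydride and palladium chemistry and is removed by fluoride at the end.

Step 6
Reactants: 8 (4S)-4-benzyl-3-{[5-(1,3-dioxolan-2-yl)-2-fluoro-3-methoxyphenyl]acetyl}-1,3-oxazolidin-2-one; 10 3-methoxy-4-(triisopropylsilyloxy)benzaldehyde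
Product: 12 (4S)-4-benzyl-3-[(2R,3S)-2-[5-(1,3-dioxolan-2-yl)-2-fluoro-3-methoxyphenyl]-3-hydroxy-3-ArG-propanoyl]-1,3-oxazolidin-2-one, via trimethylsilyl ether 11 (not isolated)
Conditions: MgCl2 (0.2 equiv), Et3N, TMSCl, EtOAc, rt; then citric acid, MeOH, 0 °C
Reagents that add atoms: chlorotrimethylsilane, C[Si](C)(C)Cl (atoms in 11 only)
Why: Evans magnesium halide-catalysed anti-aldol reaction, in which the MgCl2-chelated Z-enolate of 8 is attacked by 10 on the face away from the benzyl group through a boat-like transition state, setting C8'' (2R) and C7'' (3S) anti, while O-silylation by TMSCl frees the magnesium for turnover and mild methanolysis then releases the hydroxyl.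

Step 7
Reactants: 12 (4S)-4-benzyl-3-[(2R,3S)-2-[5-(1,3-dioxolan-2-yl)-2-fluoro-3-methoxyphenyl]-3-hydroxy-3-ArG-propanoyl]-1,3-oxazolidin-2-one
Product: 13 (1S,2S)-2-[5-(1,3-dioxolan-2-yl)-2-fluoro-3-methoxyphenyl]-1-ArG-propane-1,3-diol
Conditions: LiBH4, MeOH (1 equiv), THF, 0 °C
Reagents that add atoms: none
Why: Reductive cleavage of the N-acyl oxazolidinone by LiBH4 gives the 1,3-diol and returns the auxiliary without touching the acetal, the aryl fluoride or either stereocentre (the descriptor at C8'' changes from R to S only through CIP ranking).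

Step 8
Reactants: 13 (1S,2S)-2-[5-(1,3-dioxolan-2-yl)-2-fluoro-3-methoxyphenyl]-1-ArG-propane-1,3-diol
Product: 14 (1S,2S)-2-[5-(1,3-dioxolan-2-yl)-2-fluoro-3-methoxyphenyl]-1-ArG-3-(triisopropylsilyloxy)propan-1-ol
Conditions: TIPSCl (1.1 equiv), imidazole, CH2Cl2, 0 °C → rt
Reagents that add atoms: chlorotriisopropylsilane, CC(C)[Si](Cl)(C(C)C)C(C)C
Why: Sterically controlled silyl ether formation, the bulky chlorosilane reacting with the primary C9'' hydroxyl far faster than with the hindered secondary benzylic C7'' hydroxyl.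

Step 9
Reactants: 14 (1S,2S)-2-[5-(1,3-dioxolan-2-yl)-2-fluoro-3-methoxyphenyl]-1-ArG-3-(triisopropylsilyloxy)propan-1-ol
Product: 15 4-fluoro-3-[(1S,2S)-1-hydroxy-1-ArG-3-(triisopropylsilyloxy)propan-2-yl]-5-methoxybenzaldehyde
Conditions: PPTS (0.3 equiv), acetone/H2O (10:1), 50 °C
Reagents that add atoms: water, O
Why: Mild acid-catalysed acetal hydrolysis unmasks the formyl group, now the SNAr activator, under conditions that should leave the TIPS ethers and the benzylic alcohol intact.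

Step 10
Reactants: 15 4-fluoro-3-[(1S,2S)-1-hydroxy-1-ArG-3-(triisopropylsilyloxy)propan-2-yl]-5-methoxybenzaldehyde
Product: 17 (2S,3S)-7-methoxy-2-ArG-3-[(triisopropylsilyloxy)methyl]-2,3-dihydro-1-benzofuran-5-carbaldehyde, via potassium alkoxide 16 (not isolated)
Conditions: KN(SiMe3)2 (1.05 equiv, added slowly), THF (0.02 M), −78 °C → 0 °C
Reagents that add atoms: potassium bis(trimethylsilyl)amide, C[Si](C)(C)[N-][Si](C)(C)C.[K+] (potassium in 16 only)
Why: The amide deprotonates the C7'' hydroxyl and the potassium alkoxide adds to C4', giving a Meisenheimer adduct whose charge rests on the para formyl oxygen, after which fluoride leaves (addition–elimination, SNAr). The closest known reaction type is the base-induced cyclisation of 2-(2-fluoroaryl)ethanols bearing a para carbonyl group to 2,3-dihydrobenzofurans. The dihydrofuran ring closes in the 5-exo-trig mode at an arene carbon, O4'–C4' being the only bond formed. No stereocentre is created and none is at risk, because the C7''–O and C8''–C5' bonds are neither made nor broken, so the anti (1S,2S) open chain is carried unchanged into the strained cis-(2S,3S) ring, which a closure forming the C7''–O bond at the easily ionised benzylic carbon would not ensure. The step needs O7'' and not O9'' to attack, and as C7'' and C9'' both hang on C8'' either oxygen would close a five-membered ring, so ring size gives no bias: the selectivity rests on O9'' carrying a TIPS group whose 1,5 oxygen-to-oxygen shift onto the hindered secondary alkoxide should be slow at or below 0 °C. Slow addition of one equivalent of base to the cold alcohol keeps the amide from adding to the formyl group, and hemiacetal formation between alkoxide and aldehyde is reversible.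

Step 11
Reactants: 10 3-methoxy-4-(triisopropylsilyloxy)benzaldehyde
Product: 18 (1R)-1-ArG-3-(trimethylsilyl)prop-2-yn-1-ol
Conditions: ethynyltrimethylsilane, Et2Zn, Cy2NH (cat.), Et2O, rt; (S)-BINOL (20 mol%), Ti(OiPr)4 (50 mol%), then 10, rt; aqueous work-up
Reagents that add atoms: ethynyltrimethylsilane, C#C[Si](C)(C)C
Why: Catalytic asymmetric alkynylzinc addition to an aryl aldehyde under BINOL–Ti(OiPr)4 control, the (S)-BINOL complex being the antipode expected to direct the alkynyl group to the Si face of the formyl group, which sets the future C7 stereocentre.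

Step 12
Reactants: 18 (1R)-1-ArG-3-(trimethylsilyl)prop-2-yn-1-ol
Product: 19 (1S)-1-ArG-prop-2-yn-1-ol
Conditions: K2CO3 (0.2 equiv), MeOH, 0 °C
Reagents that add atoms: none
Why: Base-catalysed methanolysis (protodesilylation of an alkynylsilane) cleaves the C(sp)–Si bond much faster than the hindered aryl O–TIPS bond at 0 °C; the descriptor changes to S only because ethynyl ranks below aryl.

Step 13
Reactants: 19 (1S)-1-ArG-prop-2-yn-1-ol
Product: 20 (1S)-1-ArG-1-(trimethylsilyloxy)prop-2-yne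
Conditions: TMSCl, imidazole, CH2Cl2, 0 °C
Reagents that add atoms: chlorotrimethylsilane, C[Si](C)(C)Cl
Why: Silyl ether formation masks the propargylic hydroxyl so that it does not consume or perturb the zinc/titanium catalyst of the next step, TMS being chosen because it is lost in the work-up there.

Step 14
Reactants: 17 (2S,3S)-7-methoxy-2-ArG-3-[(triisopropylsilyloxy)methyl]-2,3-dihydro-1-benzofuran-5-carbaldehyde; 20 (1S)-1-ArG-1-(trimethylsilyloxy)prop-2-yne
Product: 23 (1R,4R)-1-ArG-4-Bf-but-2-yne-1,4-diol, via ethylzinc acetylide 21 (not isolated), via mono-trimethylsilyl ether 22 (not isolated)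
Conditions: 20 (2 equiv), Et2Zn, Cy2NH (cat.), Et2O, rt; (S)-BINOL (40 mol%), Ti(OiPr)4, then 17, rt; citric acid, MeOH, 0 °C
Reagents that add atoms: diethylzinc, CC[Zn]CC (zinc and ethyl in 21 only)
Why: Second BINOL–Ti(OiPr)4-controlled alkynylzinc addition, the (S)-BINOL complex again expected to deliver the alkynyl group to the Si face of the formyl group of 17 and so set C7' (R in the diol); the distant stereocentres of both partners should exert no bias, the ArG-bearing carbinol is unchanged in space (its descriptor becomes R once the alkyne is internal), and methanolysis removes the TMS ether.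

Step 15
Reactants: 23 (1R,4R)-1-ArG-4-Bf-but-2-yne-1,4-diol
Product: 24 (1R,2E,4R)-1-ArG-4-Bf-2,3-diiodobut-2-ene-1,4-diol
Conditions: I2 (1.5 equiv), NaHCO3, CH2Cl2, rt, dark; aq Na2S2O3
Reagents that add atoms: iodine, II
Why: Electrophilic anti-addition of iodine to the alkyne gives the (E)-diiodide, in which each iodine is cis to the carbinol carbon on the other alkene carbon as lactone formation requires, while NaHCO3 keeps the medium neutral so that the benzylic carbinols do not ionise.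

Step 16
Reactants: 24 (1R,2E,4R)-1-ArG-4-Bf-2,3-diiodobut-2-ene-1,4-diol
Product: 26 (2R,6R)-2-ArG-6-Bf-3,7-dioxabicyclo[3.3.0]oct-1(5)-ene-4,8-dione, via iodobutenolide 25 (not isolated)
Conditions: PdCl2(PPh3)2 (5 mol%), CO (5 atm), 2,6-lutidine, THF, 45 °C
Reagents that add atoms: carbon monoxide, [C-]#[O+]
Why: Palladium-catalysed cyclocarbonylation of γ-hydroxy vinyl iodides to butenolides, run at both C–I bonds: oxidative addition to zerovalent palladium, CO insertion and capture of each acylpalladium by the hydroxyl held cis across the alkene close both lactone rings and form C8–C9 and C8'–C9' without touching C7 or C7', the weak base 2,6-lutidine being chosen so that the acidic γ-hydrogens are not removed.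

Step 17
Reactants: 26 (2R,6R)-2-ArG-6-Bf-3,7-dioxabicyclo[3.3.0]oct-1(5)-ene-4,8-dione
Product: 27 (1R,2S,5R,6S)-2-ArG-6-Bf-3,7-dioxabicyclo[3.3.0]octane-4,8-dione
Conditions: H2 (4 atm), 5% Rh/Al2O3, EtOAc, rt
Reagents that add atoms: none
Why: Heterogeneous catalytic syn-hydrogenation, in which both aryl groups lie on the same face of the flat ene-bislactone so that the alkene binds to the metal through the other face and both hydrogens are added there, setting C8 and C8' with all four ring hydrogens cis (cis-fused, both aryls endo); rhodium is used for its low tendency to cleave benzylic C–O bonds.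

Step 18
Reactants: 27 (1R,2S,5R,6S)-2-ArG-6-Bf-3,7-dioxabicyclo[3.3.0]octane-4,8-dione
Product: 28 (1S,2S,3S,4S)-1-ArG-4-Bf-2,3-bis(hydroxymethyl)butane-1,4-diol
Conditions: LiAlH4, THF, −20 °C → 0 °C; then Na2SO4·10H2O
Reagents that add atoms: none
Why: Hydride reduction of both lactones with LiAlH4 gives the tetraol, and no stereocentre is touched.

Step 19
Reactants: 28 (1S,2S,3S,4S)-1-ArG-4-Bf-2,3-bis(hydroxymethyl)butane-1,4-diol
Product: 31 (1S,2S,5S,6S)-2-ArG-6-Bf-3,7-dioxabicyclo[3.3.0]octane, via bis-tosylate 29 (not isolated), via monocyclic tosylate 30 (not isolated)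
Conditions: TsCl (2.2 equiv), pyridine, DMAP (cat.), 0 °C; then 50 °C
Reagents that add atoms: 4-methylbenzenesulfonyl chloride, Cc1ccc(cc1)S(Cl)(=O)=O (atoms in 29 and 30 only)
Why: Selective tosylation of the two primary hydroxyls followed by two intramolecular Williamson etherifications (5-exo-tet), each benzylic hydroxyl displacing the tosylate on its 1,4-related carbon, so the C7–O and C7'–O bonds are never broken and the endo configuration of both aryl groups is retained.

Step 20
Reactants: 31 (1S,2S,5S,6S)-2-ArG-6-Bf-3,7-dioxabicyclo[3.3.0]octane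
Product: 32 CNP0303197.1, 4-[(1S,2S,5S,6S)-6-[(2S,3S)-2-(4-hydroxy-3-methoxyphenyl)-3-(hydroxymethyl)-7-methoxy-2,3-dihydro-1-benzofuran-5-yl]-3,7-dioxabicyclo[3.3.0]octan-2-yl]-2-methoxyphenol
Conditions: Bu4NF, AcOH (1:1), THF, 0 °C → rt
Reagents that add atoms: none
Why: Fluoride-induced cleavage of the two aryl silyl ethers and the one alkyl silyl ether, buffered with acetic acid to avoid both acid-induced epimerisation of the benzylic ethers and phenoxide-driven quinone methide formation.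

**Compound list**

1 | 4-fluoro-3-methoxybenzaldehyde | COc1cc(C=O)ccc1F | starting material
2 | 2-(4-fluoro-3-methoxyphenyl)-1,3-dioxolane | COc1cc(C2OCCO2)ccc1F | intermediate
3 | [5-(1,3-dioxolan-2-yl)-2-fluoro-3-methoxyphenyl]lithium (not isolated) | COc1cc(C2OCCO2)cc([Li])c1F | intermediate
4 | 2-[5-(1,3-dioxolan-2-yl)-2-fluoro-3-methoxyphenyl]ethanol | COc1cc(C2OCCO2)cc(CCO)c1F | intermediate
5 | [5-(1,3-dioxolan-2-yl)-2-fluoro-3-methoxyphenyl]acetic acid | COc1cc(C2OCCO2)cc(CC(=O)O)c1F | intermediate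
6 | (S)-4-benzyl-1,3-oxazolidin-2-one | O=C1N[C@@H](Cc2ccccc2)CO1 | starting material
7 | mixed anhydride of 5 with pivalic acid (not isolated) | COc1cc(C2OCCO2)cc(CC(=O)OC(=O)C(C)(C)C)c1F | intermediate
8 | (4S)-4-benzyl-3-{[5-(1,3-dioxolan-2-yl)-2-fluoro-3-methoxyphenyl]acetyl}-1,3-oxazolidin-2-one | COc1cc(C2OCCO2)cc(CC(=O)N2[C@@H](Cc3ccccc3)COC2=O)c1F | intermediate
9 | vanillin (4-hydroxy-3-methoxybenzaldehyde) | COc1cc(C=O)ccc1O | starting material
10 | 3-methoxy-4-(triisopropylsilyloxy)benzaldehyde | COc1cc(C=O)ccc1O[Si](C(C)C)(C(C)C)C(C)C | intermediate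
11 | O-trimethylsilyl ether of aldol 12 (not isolated) | COc1cc(C2OCCO2)cc([C@@H](C(=O)N2[C@@H](Cc3ccccc3)COC2=O)[C@@H](c2ccc(O[Si](C(C)C)(C(C)C)C(C)C)c(OC)c2)O[Si](C)(C)C)c1F | intermediate
12 | (4S)-4-benzyl-3-[(2R,3S)-2-[5-(1,3-dioxolan-2-yl)-2-fluoro-3-methoxyphenyl]-3-hydroxy-3-ArG-propanoyl]-1,3-oxazolidin-2-one | COc1cc(C2OCCO2)cc([C@@H](C(=O)N2[C@@H](Cc3ccccc3)COC2=O)[C@@H](c2ccc(O[Si](C(C)C)(C(C)C)C(C)C)c(OC)c2)O)c1F | intermediate
13 | (1S,2S)-2-[5-(1,3-dioxolan-2-yl)-2-fluoro-3-methoxyphenyl]-1-ArG-propane-1,3-diol | COc1cc(C2OCCO2)cc([C@@H](CO)[C@@H](c2ccc(O[Si](C(C)C)(C(C)C)C(C)C)c(OC)c2)O)c1F | intermediate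
14 | (1S,2S)-2-[5-(1,3-dioxolan-2-yl)-2-fluoro-3-methoxyphenyl]-1-ArG-3-(triisopropylsilyloxy)propan-1-ol | COc1cc(C2OCCO2)cc([C@@H](CO[Si](C(C)C)(C(C)C)C(C)C)[C@@H](c2ccc(O[Si](C(C)C)(C(C)C)C(C)C)c(OC)c2)O)c1F | intermediate
15 | 4-fluoro-3-[(1S,2S)-1-hydroxy-1-ArG-3-(triisopropylsilyloxy)propan-2-yl]-5-methoxybenzaldehyde (key-step precursor) | COc1cc(C=O)cc([C@@H](CO[Si](C(C)C)(C(C)C)C(C)C)[C@@H](c2ccc(O[Si](C(C)C)(C(C)C)C(C)C)c(OC)c2)O)c1F | intermediate
16 | potassium alkoxide of 15 (not isolated) | COc1cc(C=O)cc([C@@H](CO[Si](C(C)C)(C(C)C)C(C)C)[C@@H](c2ccc(O[Si](C(C)C)(C(C)C)C(C)C)c(OC)c2)[O-])c1F.[K+] | intermediate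
17 | (2S,3S)-7-methoxy-2-ArG-3-[(triisopropylsilyloxy)methyl]-2,3-dihydro-1-benzofuran-5-carbaldehyde (cis; key-step product) | O=Cc1cc(OC)c2c(c1)[C@@H](CO[Si](C(C)C)(C(C)C)C(C)C)[C@@H](c1ccc(O[Si](C(C)C)(C(C)C)C(C)C)c(OC)c1)O2 | intermediate
18 | (1R)-1-ArG-3-(trimethylsilyl)prop-2-yn-1-ol | COc1cc([C@@H](O)C#C[Si](C)(C)C)ccc1O[Si](C(C)C)(C(C)C)C(C)C | intermediate
19 | (1S)-1-ArG-prop-2-yn-1-ol | COc1cc([C@@H](O)C#C)ccc1O[Si](C(C)C)(C(C)C)C(C)C | intermediate
20 | (1S)-1-ArG-1-(trimethylsilyloxy)prop-2-yne | COc1cc([C@@H](O[Si](C)(C)C)C#C)ccc1O[Si](C(C)C)(C(C)C)C(C)C | intermediate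
21 | ethylzinc acetylide of 20 (not isolated) | COc1cc([C@@H](O[Si](C)(C)C)C#C[Zn]CC)ccc1O[Si](C(C)C)(C(C)C)C(C)C | intermediate
22 | 1-O-trimethylsilyl ether of diol 23 (silyl on the ArG-bearing carbinol; not isolated) | COc1cc([C@@H](O[Si](C)(C)C)C#C[C@H](O)c2cc(OC)c3c(c2)[C@@H](CO[Si](C(C)C)(C(C)C)C(C)C)[C@@H](c2ccc(O[Si](C(C)C)(C(C)C)C(C)C)c(OC)c2)O3)ccc1O[Si](C(C)C)(C(C)C)C(C)C | intermediate
23 | (1R,4R)-1-ArG-4-Bf-but-2-yne-1,4-diol | COc1cc([C@@H](O)C#C[C@H](O)c2cc(OC)c3c(c2)[C@@H](CO[Si](C(C)C)(C(C)C)C(C)C)[C@@H](c2ccc(O[Si](C(C)C)(C(C)C)C(C)C)c(OC)c2)O3)ccc1O[Si](C(C)C)(C(C)C)C(C)C | intermediate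
24 | (1R,2E,4R)-1-ArG-4-Bf-2,3-diiodobut-2-ene-1,4-diol | COc1cc([C@@H](O)/C(I)=C(I)/[C@H](O)c2cc(OC)c3c(c2)[C@@H](CO[Si](C(C)C)(C(C)C)C(C)C)[C@@H](c2ccc(O[Si](C(C)C)(C(C)C)C(C)C)c(OC)c2)O3)ccc1O[Si](C(C)C)(C(C)C)C(C)C | intermediate
25 | (5R)-5-Bf-3-[(R)-hydroxy(ArG)methyl]-4-iodofuran-2(5H)-one (not isolated) | O=C1O[C@H](c2cc(OC)c3c(c2)[C@@H](CO[Si](C(C)C)(C(C)C)C(C)C)[C@@H](c2ccc(O[Si](C(C)C)(C(C)C)C(C)C)c(OC)c2)O3)C(I)=C1[C@H](O)c1ccc(O[Si](C(C)C)(C(C)C)C(C)C)c(OC)c1 | intermediate
26 | (2R,6R)-2-ArG-6-Bf-3,7-dioxabicyclo[3.3.0]oct-1(5)-ene-4,8-dione (both aryl groups on one face) | O=C1O[C@H](c3cc(OC)c4c(c3)[C@@H](CO[Si](C(C)C)(C(C)C)C(C)C)[C@@H](c3ccc(O[Si](C(C)C)(C(C)C)C(C)C)c(OC)c3)O4)C2=C1[C@@H](c1ccc(O[Si](C(C)C)(C(C)C)C(C)C)c(OC)c1)OC2=O | intermediate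
27 | (1R,2S,5R,6S)-2-ArG-6-Bf-3,7-dioxabicyclo[3.3.0]octane-4,8-dione (cis-fused, both aryls endo) | COc1cc([C@H]2OC(=O)[C@@H]3[C@H]2C(=O)O[C@@H]3c2cc(OC)c3c(c2)[C@@H](CO[Si](C(C)C)(C(C)C)C(C)C)[C@@H](c2ccc(O[Si](C(C)C)(C(C)C)C(C)C)c(OC)c2)O3)ccc1O[Si](C(C)C)(C(C)C)C(C)C | intermediate
28 | (1S,2S,3S,4S)-1-ArG-4-Bf-2,3-bis(hydroxymethyl)butane-1,4-diol | COc1cc([C@@H](O)[C@H](CO)[C@@H](CO)[C@H](O)c2cc(OC)c3c(c2)[C@@H](CO[Si](C(C)C)(C(C)C)C(C)C)[C@@H](c2ccc(O[Si](C(C)C)(C(C)C)C(C)C)c(OC)c2)O3)ccc1O[Si](C(C)C)(C(C)C)C(C)C | intermediate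
29 | bis(4-methylbenzenesulfonate) of the two primary hydroxyls of 28 (not isolated) | COc1cc([C@@H](O)[C@H](COS(=O)(=O)c2ccc(C)cc2)[C@@H](COS(=O)(=O)c2ccc(C)cc2)[C@H](O)c2cc(OC)c3c(c2)[C@@H](CO[Si](C(C)C)(C(C)C)C(C)C)[C@@H](c2ccc(O[Si](C(C)C)(C(C)C)C(C)C)c(OC)c2)O3)ccc1O[Si](C(C)C)(C(C)C)C(C)C | intermediate
30 | {(2S,3S,4S)-2-ArG-4-[(S)-Bf(hydroxy)methyl]tetrahydrofuran-3-yl}methyl 4-methylbenzenesulfonate (first ring closed; not isolated) | COc1cc([C@H]2OC[C@@H]([C@H](O)c3cc(OC)c4c(c3)[C@@H](CO[Si](C(C)C)(C(C)C)C(C)C)[C@@H](c3ccc(O[Si](C(C)C)(C(C)C)C(C)C)c(OC)c3)O4)[C@H]2COS(=O)(=O)c2ccc(C)cc2)ccc1O[Si](C(C)C)(C(C)C)C(C)C | intermediate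
31 | (1S,2S,5S,6S)-2-ArG-6-Bf-3,7-dioxabicyclo[3.3.0]octane (tris-TIPS ether of the target) | COc1cc([C@H]2OC[C@@H]3[C@H]2CO[C@@H]3c2cc(OC)c3c(c2)[C@@H](CO[Si](C(C)C)(C(C)C)C(C)C)[C@@H](c2ccc(O[Si](C(C)C)(C(C)C)C(C)C)c(OC)c2)O3)ccc1O[Si](C(C)C)(C(C)C)C(C)C | intermediate
32 | CNP0303197.1 | COc1cc([C@H]2OC[C@@H]3[C@H]2CO[C@@H]3c2cc(OC)c3c(c2)[C@@H](CO)[C@@H](c2ccc(O)c(OC)c2)O3)ccc1O | target

**Step count**

Total: 20 steps. Longest linear sequence: 16 steps (steps 1–4, 6–10, 14–20, from 1 to 32). Steps 5 and 11–13 are side branches.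

**Steps most likely to fail**

Step 10. The TIPS group may migrate from O9'' to the C7'' alkoxide, after which the freed primary alkoxide would close the isomeric dihydrobenzofuran; the alkoxide may also be lost by hydride transfer or addition to the formyl group. Fallback (sets out from 13, returns at 17): the primary hydroxyl of 13 is capped with a group that cannot migrate. The dibutylstannylene acetal (Bu2SnO, toluene, reflux) is alkylated with 4-methoxybenzyl chloride and CsF in DMF to give (1S,2S)-2-[5-(1,3-dioxolan-2-yl)-2-fluoro-3-methoxyphenyl]-3-[(4-methoxybenzyl)oxy]-1-ArG-propan-1-ol F1. Deacetalisation as in step 9 gives 4-fluoro-3-[(1S,2S)-1-hydroxy-3-[(4-methoxybenzyl)oxy]-1-ArG-propan-2-yl]-5-methoxybenzaldehyde F2. Its closure with KN(SiMe3)2 in THF can then be driven at room temperature, giving (2S,3S)-7-methoxy-3-{[(4-methoxybenzyl)oxy]methyl}-2-ArG-2,3-dihydro-1-benzofuran-5-carbaldehyde F3. Oxidative debenzylation with DDQ in CH2Cl2/pH 7 buffer at 0 °C gives (2S,3S)-3-(hydroxymethyl)-7-methoxy-2-ArG-2,3-dihydro-1-benzofuran-5-carbaldehyde F4, and silylation with TIPSCl/imidazole returns the route to 17.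

Step 16. Carbon monoxide insertion may lag behind loss of iodide from the vinylpalladium intermediate, which regenerates the alkyne; the sequence may stall at iodobutenolide 25; or the γ-hydrogens may be removed, epimerising C7 and C7'. Fallback (sets out from 24, returns at 26): a base-free double Stille coupling of 24 with (tributylstannyl)methanol (Pd(PPh3)4, CuI, dioxane, 80 °C) retains the alkene geometry and gives (1R,2E,4R)-1-ArG-4-Bf-2,3-bis(hydroxymethyl)but-2-ene-1,4-diol F5. Oxidation with TEMPO/PhI(OAc)2 in CH2Cl2 converts each primary allylic alcohol into the aldehyde, which closes to the lactol with the cis-disposed benzylic hydroxyl and is oxidised on to the butenolide, giving 26.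

Step 17. The tetrasubstituted alkene may resist hydrogenation; it may migrate toward the aryl-bearing carbons and erase their configuration; or hydrogenolysis of the benzylic C–O bonds (lactone C–O, dihydrobenzofuran C2–O) may overtake the reduction. Fallback (sets out from 26, returns at 27): conjugate addition of thiophenol (PhSH, cat. PhSLi, THF, 0 °C) on the face away from the aryl groups, with protonation of the enolate on the same face, gives the cis-fused bridgehead sulfide, the 1-(phenylsulfanyl) derivative of 27 with sulfur on the convex face at the bridgehead next to the ArG-bearing carbon F6. Radical desulfurisation with Bu3SnH/AIBN in toluene at 80 °C delivers hydrogen to the bridgehead radical from the convex face and gives 27 without a metal surface.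

**Further compounds**

F1 | step 10 | (1S,2S)-2-[5-(1,3-dioxolan-2-yl)-2-fluoro-3-methoxyphenyl]-3-[(4-methoxybenzyl)oxy]-1-ArG-propan-1-ol | COc1cc(C2OCCO2)cc([C@@H](COCc2ccc(OC)cc2)[C@@H](c2ccc(O[Si](C(C)C)(C(C)C)C(C)C)c(OC)c2)O)c1F
F2 | step 10 | 4-fluoro-3-[(1S,2S)-1-hydroxy-3-[(4-methoxybenzyl)oxy]-1-ArG-propan-2-yl]-5-methoxybenzaldehyde | COc1cc(C=O)cc([C@@H](COCc2ccc(OC)cc2)[C@@H](c2ccc(O[Si](C(C)C)(C(C)C)C(C)C)c(OC)c2)O)c1F
F3 | step 10 | (2S,3S)-7-methoxy-3-{[(4-methoxybenzyl)oxy]methyl}-2-ArG-2,3-dihydro-1-benzofuran-5-carbaldehyde | O=Cc1cc(OC)c2c(c1)[C@@H](COCc1ccc(OC)cc1)[C@@H](c1ccc(O[Si](C(C)C)(C(C)C)C(C)C)c(OC)c1)O2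
F4 | step 10 | (2S,3S)-3-(hydroxymethyl)-7-methoxy-2-ArG-2,3-dihydro-1-benzofuran-5-carbaldehyde | O=Cc1cc(OC)c2c(c1)[C@@H](CO)[C@@H](c1ccc(O[Si](C(C)C)(C(C)C)C(C)C)c(OC)c1)O2
F5 | step 16 | (1R,2E,4R)-1-ArG-4-Bf-2,3-bis(hydroxymethyl)but-2-ene-1,4-diol | COc1cc([C@@H](O)/C(CO)=C(CO)/[C@H](O)c2cc(OC)c3c(c2)[C@@H](CO[Si](C(C)C)(C(C)C)C(C)C)[C@@H](c2ccc(O[Si](C(C)C)(C(C)C)C(C)C)c(OC)c2)O3)ccc1O[Si](C(C)C)(C(C)C)C(C)C
F6 | step 17 | 1-(phenylsulfanyl) derivative of 27 (sulfur on the convex face at the bridgehead next to the ArG-bearing carbon) | COc1cc([C@H]2OC(=O)[C@@H]3[C@@]2(Sc2ccccc2)C(=O)O[C@@H]3c2cc(OC)c3c(c2)[C@@H](CO[Si](C(C)C)(C(C)C)C(C)C)[C@@H](c2ccc(O[Si](C(C)C)(C(C)C)C(C)C)c(OC)c2)O3)ccc1O[Si](C(C)C)(C(C)C)C(C)C
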